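## Retrosynthetic overview

- The target is a 2'-hydroxychalcone. The acyl–vinyl bond C(=O)–Cα is cut, giving salicylaldehyde 18 and aryl alkyne 19, which are joined by Rh-catalysed alkyne hydroacylation (the formyl C–H adds across the C≡C, so every atom of both partners ends in the product).
- Enabling feature: the free phenolic O–H on C2' of ring A (the resorcinol ring), ortho to C1' that carries the carbonyl carbon. As a phenoxide it holds rhodium in a five-membered O,C-chelate (O2'–C2'–C1'–acyl C–Rh), so the target's own hydroxyl is the directing group and nothing has to be removed afterwards.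
- Aldehyde 18: the formyl group comes from OMOM-directed lithiation/DMF. The (R)-carbinol of the side chain comes from a catalytic asymmetric Ni/Cr coupling of arylacetaldehyde 6 with alkenyl triflate 9 (one step from 6-methylhept-5-en-2-one). Aldehyde 6 comes from 1,3-bis(methoxymethoxy)benzene by C2-lithiation/allylation and oxidative cleavage.
- No ring is formed in the route; both benzene rings are bought. The protecting groups are converted into three TBS ethers that are removed in one fluoride step after the key step.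

Key step: step 9

Remark on the chemistry: the stereocentre of the target is read as (R) (O > C3 alkenyl carbon > C1 methylene > H). Compounds 1 and 19 are taken as catalogue compounds (otherwise each is one routine protection step from resorcinol or 4-ethynylphenol).

## Route

Step 1
Reactants: 1 1,3-bis(methoxymethoxy)benzene; 2 allyl bromide (3-bromoprop-1-ene)
Product: 4 2-allyl-1,3-bis(methoxymethoxy)benzene, via 2-lithio-1,3-bis(methoxymethoxy)benzene 3 (not isolated)
Conditions: n-BuLi, THF, 0 °C to rt; CuI (10 mol%), then 2, –78 °C to rt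
Reagents that add atoms: n-butyllithium, [Li]CCCC (lithium of intermediate 3)
Why: Directed ortho-metalation, in which the two OMOM groups together direct n-BuLi to C2 between them, followed by copper-assisted allylation of the aryllithium.

Step 2
Reactants: 4 2-allyl-1,3-bis(methoxymethoxy)benzene
Product: 6 2-[2,6-bis(methoxymethoxy)phenyl]acetaldehyde, via racemic 3-[2,6-bis(methoxymethoxy)phenyl]propane-1,2-diol 5 (not isolated)
Conditions: OsO4 (2 mol%), NaIO4, 2,6-lutidine, dioxane/H2O 3:1, rt; used crude
Reagents that add atoms: sodium periodate, [Na+].[O-]I(=O)(=O)=O (terminal oxidant; the oxygen is passed on by catalytic osmium tetroxide, O=[Os](=O)(=O)=O)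
Why: Lemieux–Johnson oxidative cleavage of the terminal alkene, chosen over ozonolysis because the electron-rich resorcinol ring is left alone and the buffered medium keeps the MOM acetals intact.

Step 3
Reactants: 7 6-methylhept-5-en-2-one
Product: 9 6-methylhepta-1,5-dien-2-yl trifluoromethanesulfonate, via lithium 6-methylhepta-1,5-dien-2-olate 8 (not isolated)
Conditions: LDA, THF, –78 °C; PhNTf2, –78 to 0 °C; aq. NH4Cl
Reagents that add atoms: N-phenylbis(trifluoromethanesulfonimide), O=S(=O)(N(c1ccccc1)S(=O)(=O)C(F)(F)F)C(F)(F)F; lithium diisopropylamide, [Li]N(C(C)C)C(C)C (lithium of intermediate 8)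
Why: Kinetic enolate O-triflation, in which LDA at low temperature removes a proton from the methyl group and the terminal enolate is trapped as the 1-alken-2-yl triflate.

Step 4
Reactants: 6 2-[2,6-bis(methoxymethoxy)phenyl]acetaldehyde; 9 6-methylhepta-1,5-dien-2-yl trifluoromethanesulfonate
Product: 11 (2R)-1-[2,6-bis(methoxymethoxy)phenyl]-7-methyl-3-methylideneoct-6-en-2-ol, via chlorobis(cyclopentadienyl)zirconium (2R)-alkoxide 10 (not isolated)
Conditions: CrCl2 (10 mol%), chiral oxazoline–sulfonamide ligand (12 mol%; e.g. N-[2-(4-isopropyl-4,5-dihydrooxazol-2-yl)-6-methylphenyl]methanesulfonamide, antipode chosen for Si-face attack), proton sponge, NiCl2·2,9-dimethylphenanthroline (2 mol%), Mn, Cp2ZrCl2, LiCl, MeCN, rt; then H2O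
Reagents that add atoms: zirconocene dichloride, Cl[Zr](Cl)(C1C=CC=C1)C1C=CC=C1 (zirconium of intermediate 10)
Why: Catalytic asymmetric Nozaki–Hiyama–Kishi coupling, in which Ni inserts into the alkenyl triflate, the alkenyl group passes to Cr(III) and adds to the Si face of the aldehyde inside the chiral chromium complex to set the (R)-carbinol, while the non-basic organochromium spares the enolisable aldehyde and Cp2ZrCl2/Mn turn the chromium over.

Step 5
Reactants: 11 (2R)-1-[2,6-bis(methoxymethoxy)phenyl]-7-methyl-3-methylideneoct-6-en-2-ol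
Product: 12 tert-butyl{[(2R)-1-[2,6-bis(methoxymethoxy)phenyl]-7-methyl-3-methylideneoct-6-en-2-yl]oxy}dimethylsilane
Conditions: TBSCl, imidazole, DMAP (cat.), DMF, rt
Reagents that add atoms: tert-butyldimethylsilyl chloride, CC(C)(C)[Si](C)(C)Cl
Why: Imidazole-promoted silylation of the secondary alcohol, so that the next lithiation is not spent on an alkoxide and the allylic alcohol is masked for the rhodium step.

Step 6
Reactants: 12 tert-butyl{[(2R)-1-[2,6-bis(methoxymethoxy)phenyl]-7-methyl-3-methylideneoct-6-en-2-yl]oxy}dimethylsilane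
Product: 15 3-{(2R)-2-[(tert-butyldimethylsilyl)oxy]-7-methyl-3-methylideneoct-6-en-1-yl}-2,4-bis(methoxymethoxy)benzaldehyde, via C4-aryllithium 13 (not isolated), via lithium α-(dimethylamino)benzyl alkoxide 14 (not isolated)
Conditions: n-BuLi, TMEDA, THF, –20 to 0 °C; DMF, –78 °C to rt; aq. NH4Cl
Reagents that add atoms: N,N-dimethylformamide, CN(C)C=O; n-butyllithium, [Li]CCCC (lithium of intermediates 13, 14)
Why: Directed ortho-metalation/formylation, in which an OMOM group directs lithiation to the adjacent ring position (the two open ortho positions are equivalent) and DMF formylates the aryllithium without touching the stereocentre.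

Step 7
Reactants: 15 3-{(2R)-2-[(tert-butyldimethylsilyl)oxy]-7-methyl-3-methylideneoct-6-en-1-yl}-2,4-bis(methoxymethoxy)benzaldehyde
Product: 17 3-{(2R)-2-[(tert-butyldimethylsilyl)oxy]-7-methyl-3-methylideneoct-6-en-1-yl}-2,4-dihydroxybenzaldehyde, via bis(trimethylsilyl) aryl ether 16 (not isolated)
Conditions: TMSOTf, 2,2'-bipyridyl, MeCN, 0 °C to rt; then H2O, aq. NaHCO3
Reagents that add atoms: trimethylsilyl trifluoromethanesulfonate, C[Si](C)(C)OS(=O)(=O)C(F)(F)F (silyl groups of intermediate 16)
Why: Silyl triflate/2,2'-bipyridyl cleavage of aromatic MOM ethers, which turns the aryl acetals into aryl TMS ethers under buffered, non-protic conditions that should spare the alkyl TBS ether and both alkenes, after which water frees the two phenols.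

Step 8
Reactants: 17 3-{(2R)-2-[(tert-butyldimethylsilyl)oxy]-7-methyl-3-methylideneoct-6-en-1-yl}-2,4-dihydroxybenzaldehyde
Product: 18 4-[(tert-butyldimethylsilyl)oxy]-3-{(2R)-2-[(tert-butyldimethylsilyl)oxy]-7-methyl-3-methylideneoct-6-en-1-yl}-2-hydroxybenzaldehyde
Conditions: TBSCl (1.05 equiv), imidazole, CH2Cl2, 0 °C
Reagents that add atoms: tert-butyldimethylsilyl chloride, CC(C)(C)[Si](C)(C)Cl
Why: Chemoselective silylation, since the C4 hydroxyl is free and the more acidic one whereas the C2 hydroxyl is tied into the hydrogen bond to the formyl oxygen and flanked on both sides.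

Step 9
Reactants: 18 4-[(tert-butyldimethylsilyl)oxy]-3-{(2R)-2-[(tert-butyldimethylsilyl)oxy]-7-methyl-3-methylideneoct-6-en-1-yl}-2-hydroxybenzaldehyde; 19 tert-butyl(4-ethynylphenoxy)dimethylsilane
Product: 20 (2E)-1-[4-[(tert-butyldimethylsilyl)oxy]-3-{(2R)-2-[(tert-butyldimethylsilyl)oxy]-7-methyl-3-methylideneoct-6-en-1-yl}-2-hydroxyphenyl]-3-{4-[(tert-butyldimethylsilyl)oxy]phenyl}prop-2-en-1-one
Conditions: [RhCl(cod)]2 (2.5 mol%), dppf (5 mol%), Na2CO3 (10 mol%), toluene, 80 °C, slow addition of 19
Reagents that add atoms: none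
Why: The phenoxide of 18 binds Rh(I) and the formyl C–H adds oxidatively to give a five-membered acyl–Rh(III)–hydride chelate (Rh, O2, C2, C1, acyl C) that is held against decarbonylation; syn-insertion of the alkyne into Rh–H with rhodium on the terminal carbon and C–C reductive elimination then form the acyl–vinyl bond and release the enone. The closest known reaction type is the Rh/diphosphine-catalysed hydroacylation of alkynes with salicylaldehydes to 2-alkenoylphenols. No ring is closed (the rhodacycle is transient) and no stereocentre is formed; the (E)-geometry follows from syn-hydrometalation and retentive reductive elimination, and the side-chain stereocentre is not touched. The step needs linear over branched regioselectivity, which the aryl group of 19 should secure by steering rhodium to the unhindered terminal carbon under the bulky dppf ligand, helped by slow addition that also limits alkyne oligomerisation. It also needs chemoselectivity for the alkyne over the two side-chain alkenes, which carry no coordinating group and are not hydroacylated by chelated acyl-rhodium hydrides. The silyl ethers keep the allylic alcohol from Rh–H isomerisation to a ketone and leave the C2 hydroxyl as the only donor for the metal, and catalytic carbonate in toluene is too weak to close the 2'-hydroxychalcone to a flavanone.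

Step 10
Reactants: 20 (2E)-1-[4-[(tert-butyldimethylsilyl)oxy]-3-{(2R)-2-[(tert-butyldimethylsilyl)oxy]-7-methyl-3-methylideneoct-6-en-1-yl}-2-hydroxyphenyl]-3-{4-[(tert-butyldimethylsilyl)oxy]phenyl}prop-2-en-1-one
Product: 21 (2E)-1-{2,4-dihydroxy-3-[(2R)-2-hydroxy-7-methyl-3-methylideneoct-6-en-1-yl]phenyl}-3-(4-hydroxyphenyl)prop-2-en-1-one
Conditions: HF·pyridine, pyridine, THF, 0 °C to rt
Reagents that add atoms: none
Why: Fluoride-mediated desilylation under pyridine-buffered conditions, which should remove the two aryl and the allylic TBS ethers without acid- or base-induced change of the allylic alcohol, the alkenes or the 2'-hydroxychalcone.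

## Compound list

1 | 1,3-bis(methoxymethoxy)benzene | COCOc1cccc(OCOC)c1 | starting material
2 | allyl bromide | C=CCBr | starting material
3 | 2-lithio-1,3-bis(methoxymethoxy)benzene | [Li]c1c(OCOC)cccc1OCOC | intermediate
4 | 2-allyl-1,3-bis(methoxymethoxy)benzene | C=CCc1c(OCOC)cccc1OCOC | intermediate
5 | racemic 3-[2,6-bis(methoxymethoxy)phenyl]propane-1,2-diol | OCC(O)Cc1c(OCOC)cccc1OCOC | intermediate
6 | 2-[2,6-bis(methoxymethoxy)phenyl]acetaldehyde | O=CCc1c(OCOC)cccc1OCOC | intermediate
7 | 6-methylhept-5-en-2-one | CC(=O)CCC=C(C)C | starting material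
8 | lithium 6-methylhepta-1,5-dien-2-olate | [Li]OC(=C)CCC=C(C)C | intermediate
9 | 6-methylhepta-1,5-dien-2-yl trifluoromethanesulfonate | C=C(CCC=C(C)C)OS(=O)(=O)C(F)(F)F | intermediate
10 | chlorobis(cyclopentadienyl)zirconium alkoxide of (2R)-1-[2,6-bis(methoxymethoxy)phenyl]-7-methyl-3-methylideneoct-6-en-2-ol | C=C(CCC=C(C)C)[C@H](O[Zr](Cl)(C1C=CC=C1)C1C=CC=C1)Cc1c(OCOC)cccc1OCOC | intermediate
11 | (2R)-1-[2,6-bis(methoxymethoxy)phenyl]-7-methyl-3-methylideneoct-6-en-2-ol | C=C(CCC=C(C)C)[C@H](O)Cc1c(OCOC)cccc1OCOC | intermediate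
12 | tert-butyl{[(2R)-1-[2,6-bis(methoxymethoxy)phenyl]-7-methyl-3-methylideneoct-6-en-2-yl]oxy}dimethylsilane | C=C(CCC=C(C)C)[C@H](O[Si](C)(C)C(C)(C)C)Cc1c(OCOC)cccc1OCOC | intermediate
13 | C4-aryllithium of 12 (lithium ortho to one OMOM group) | C=C(CCC=C(C)C)[C@H](O[Si](C)(C)C(C)(C)C)Cc1c(OCOC)ccc([Li])c1OCOC | intermediate
14 | lithium α-(dimethylamino)benzyl alkoxide (DMF adduct of 13; mixture at the new carbon) | C=C(CCC=C(C)C)[C@H](O[Si](C)(C)C(C)(C)C)Cc1c(OCOC)ccc(C(O[Li])N(C)C)c1OCOC | intermediate
15 | 3-{(2R)-2-[(tert-butyldimethylsilyl)oxy]-7-methyl-3-methylideneoct-6-en-1-yl}-2,4-bis(methoxymethoxy)benzaldehyde | C=C(CCC=C(C)C)[C@H](O[Si](C)(C)C(C)(C)C)Cc1c(OCOC)ccc(C=O)c1OCOC | intermediate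
16 | 3-{(2R)-2-[(tert-butyldimethylsilyl)oxy]-7-methyl-3-methylideneoct-6-en-1-yl}-2,4-bis[(trimethylsilyl)oxy]benzaldehyde | C=C(CCC=C(C)C)[C@H](O[Si](C)(C)C(C)(C)C)Cc1c(O[Si](C)(C)C)ccc(C=O)c1O[Si](C)(C)C | intermediate
17 | 3-{(2R)-2-[(tert-butyldimethylsilyl)oxy]-7-methyl-3-methylideneoct-6-en-1-yl}-2,4-dihydroxybenzaldehyde | C=C(CCC=C(C)C)[C@H](O[Si](C)(C)C(C)(C)C)Cc1c(O)ccc(C=O)c1O | intermediate
18 | 4-[(tert-butyldimethylsilyl)oxy]-3-{(2R)-2-[(tert-butyldimethylsilyl)oxy]-7-methyl-3-methylideneoct-6-en-1-yl}-2-hydroxybenzaldehyde | C=C(CCC=C(C)C)[C@H](O[Si](C)(C)C(C)(C)C)Cc1c(O[Si](C)(C)C(C)(C)C)ccc(C=O)c1O | intermediate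
19 | tert-butyl(4-ethynylphenoxy)dimethylsilane | C#Cc1ccc(O[Si](C)(C)C(C)(C)C)cc1 | starting material
20 | (2E)-1-[4-[(tert-butyldimethylsilyl)oxy]-3-{(2R)-2-[(tert-butyldimethylsilyl)oxy]-7-methyl-3-methylideneoct-6-en-1-yl}-2-hydroxyphenyl]-3-{4-[(tert-butyldimethylsilyl)oxy]phenyl}prop-2-en-1-one | C=C(CCC=C(C)C)[C@H](O[Si](C)(C)C(C)(C)C)Cc1c(O[Si](C)(C)C(C)(C)C)ccc(C(=O)/C=C/c2ccc(O[Si](C)(C)C(C)(C)C)cc2)c1O | intermediate
21 | (2E)-1-{2,4-dihydroxy-3-[(2R)-2-hydroxy-7-methyl-3-methylideneoct-6-en-1-yl]phenyl}-3-(4-hydroxyphenyl)prop-2-en-1-one | C=C(CCC=C(C)C)[C@H](O)Cc1c(O)ccc(C(=O)/C=C/c2ccc(O)cc2)c1O | target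

## Step count and risks

Total step count: 10. Longest linear sequence: 9 steps (steps 1, 2, 4, 5, 6, 7, 8, 9, 10, from compound 1); step 3 is a one-step side branch.

Steps most likely to fail:

1. Step 9. The Rh–H insertion may take the wrong regiochemistry (branched 2-aryl enone), the alkyne may oligomerise at rhodium, or the product may close to a flavanone. Fallback (same bond, stoichiometric organometallic instead of C–H activation): alkyne 19 would be hydrozirconated with Cp2Zr(H)Cl to the (E)-alkenylzirconocene chloride F1 and transmetalated with Me2Zn to the (E)-alkenyl(methyl)zinc F2. This would be added in excess (the first equivalent is spent on the phenol) to aldehyde 18 to give the allylic alcohol F3 as a mixture of carbinol epimers. MnO2 in CH2Cl2 would then oxidise the doubly activated carbinol, and the route is rejoined at protected chalcone 20.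

2. Step 4. Facial selectivity of the alkenylchromium addition may be poor, or turnover with the triflate may be sluggish. Fallback (stereocentre set by reduction instead of by C–C bond formation): aldehyde 6 and triflate 9 would be coupled without chiral ligand (CrCl2, cat. NiCl2, DMF) to the racemic alcohol F4. This would be oxidised with Dess–Martin periodinane to the enone F5 and reduced with catecholborane under (S)-2-methyl-CBS-oxazaborolidine catalysis at low temperature, the 2-substituted vinyl group acting as the large substituent. The route is rejoined at (R)-alcohol 11.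

3. Step 7. The double acetal cleavage may stall after the chelated MOM group has gone, or the silyl triflate may ionise the allylic silyl ether. Fallback (only the chelation-activated acetal is removed before the key step; the other is carried to the end): aldehyde 15 would be treated with MgBr2·OEt2, which cleaves only the MOM ether ortho to the formyl group, to give the mono-MOM salicylaldehyde F6. Hydroacylation of F6 with 19 under the step 9 conditions would give the chalcone F7. HF·pyridine would then remove the silyl ethers to give the 4'-O-MOM chalcone F8. Dilute HCl in methanol at room temperature, the usual last step for prenylated chalcones, would remove the remaining acetal, and the route is rejoined at target 21.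

Further compounds
F1 | step 9 | chloro[(E)-2-{4-[(tert-butyldimethylsilyl)oxy]phenyl}ethenyl]bis(cyclopentadienyl)zirconium | Cl[Zr](/C=C/c1ccc(O[Si](C)(C)C(C)(C)C)cc1)(C1C=CC=C1)C1C=CC=C1
F2 | step 9 | [(E)-2-{4-[(tert-butyldimethylsilyl)oxy]phenyl}ethenyl](methyl)zinc | C[Zn]/C=C/c1ccc(O[Si](C)(C)C(C)(C)C)cc1
F3 | step 9 | (2E)-1-[4-[(tert-butyldimethylsilyl)oxy]-3-{(2R)-2-[(tert-butyldimethylsilyl)oxy]-7-methyl-3-methylideneoct-6-en-1-yl}-2-hydroxyphenyl]-3-{4-[(tert-butyldimethylsilyl)oxy]phenyl}prop-2-en-1-ol (carbinol epimers) | C=C(CCC=C(C)C)[C@H](O[Si](C)(C)C(C)(C)C)Cc1c(O[Si](C)(C)C(C)(C)C)ccc(C(O)/C=C/c2ccc(O[Si](C)(C)C(C)(C)C)cc2)c1O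
F4 | step 4 | racemic 1-[2,6-bis(methoxymethoxy)phenyl]-7-methyl-3-methylideneoct-6-en-2-ol | C=C(CCC=C(C)C)C(O)Cc1c(OCOC)cccc1OCOC
F5 | step 4 | 1-[2,6-bis(methoxymethoxy)phenyl]-7-methyl-3-methylideneoct-6-en-2-one | C=C(CCC=C(C)C)C(=O)Cc1c(OCOC)cccc1OCOC
F6 | step 7 | 3-{(2R)-2-[(tert-butyldimethylsilyl)oxy]-7-methyl-3-methylideneoct-6-en-1-yl}-2-hydroxy-4-(methoxymethoxy)benzaldehyde | C=C(CCC=C(C)C)[C@H](O[Si](C)(C)C(C)(C)C)Cc1c(OCOC)ccc(C=O)c1O
F7 | step 7 | (2E)-1-[3-{(2R)-2-[(tert-butyldimethylsilyl)oxy]-7-methyl-3-methylideneoct-6-en-1-yl}-2-hydroxy-4-(methoxymethoxy)phenyl]-3-{4-[(tert-butyldimethylsilyl)oxy]phenyl}prop-2-en-1-one | C=C(CCC=C(C)C)[C@H](O[Si](C)(C)C(C)(C)C)Cc1c(OCOC)ccc(C(=O)/C=C/c2ccc(O[Si](C)(C)C(C)(C)C)cc2)c1O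
F8 | step 7 | (2E)-1-{2-hydroxy-3-[(2R)-2-hydroxy-7-methyl-3-methylideneoct-6-en-1-yl]-4-(methoxymethoxy)phenyl}-3-(4-hydroxyphenyl)prop-2-en-1-one | C=C(CCC=C(C)C)[C@H](O)Cc1c(OCOC)ccc(C(=O)/C=C/c2ccc(O)cc2)c1O
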